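**Retrosynthetic overview**
- The target is reached from 5,6,7,8-tetramethoxy-3-(2-methoxy-3-pivaloyloxyphenyl)chromen-4-one by cleaving the chelated 5-methyl ether and then removing the pivalate.
- Key disconnection: the O1–C8a bond of the pyranone ring (ring C). Every carbon of ring A (C5, C6, C7, C8, C8a) carries oxygen, so the C8a oxygen is brought in by dehydrogenative coupling of an enol oxygen with the single free C–H of a 2,3,4,5-tetramethoxybenzoyl ring; no penta-oxygenated phenol is needed.
- The enol (an α-formyl deoxybenzoin) comes from the deoxybenzoin by aminomethylenation and hydrolysis; the deoxybenzoin comes from Friedel–Crafts acylation of 1,2,3,4-tetramethoxybenzene with an arylacetic acid.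
- The arylacetic acid comes from 2,3-dihydroxybenzaldehyde by 2-O-methylation, 3-O-pivaloylation and one-carbon homologation.
- Ring order: rings A and B are bought; ring C is the only ring formed (step 7).

Key step: step 7

Remark on the chemistry: the target has no stereocentre, and the C3–C1' axis has only one ortho substituent on ring B and should rotate freely. The compound is therefore achiral and no enantiocontrol is needed.

**Step 1**
Reactants: 1 2,3-dihydroxybenzaldehyde
Product: 2 3-hydroxy-2-methoxybenzaldehyde
Conditions: NaH (1.0 equiv), DMSO, rt; then MeI (1.0 equiv), rt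
Reagents that add atoms: iodomethane, CI
Why: Williamson ether synthesis on the monoanion: one equivalent of base should remove only the more acidic 2-OH proton (its phenoxide is conjugated with the ortho formyl group), so this oxygen is methylated while the 3-OH stays protonated.

**Step 2**
Reactants: 2 3-hydroxy-2-methoxybenzaldehyde
Product: 3 3-formyl-2-methoxyphenyl pivalate
Conditions: PivCl, Et3N, DMAP (cat.), CH2Cl2, 0 °C to rt
Reagents that add atoms: pivaloyl chloride, CC(C)(C)C(=O)Cl
Why: DMAP-catalysed O-acylation of the only free phenol; the hindered, electron-withdrawing pivalate is chosen to survive the ylide, acid and amine steps and to make ring B a poorer electron donor for step 7.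

**Step 3**
Reactants: 3 3-formyl-2-methoxyphenyl pivalate
Product: 4 2-methoxy-3-(2-methoxyethenyl)phenyl pivalate (E/Z mixture)
Conditions: MeOCH2PPh3Cl, KHMDS, THF, 0 °C; then 3, −78 to 0 °C
Reagents that add atoms: (methoxymethyl)triphenylphosphonium chloride, [Cl-].COC[P+](c1ccccc1)(c1ccccc1)c1ccccc1
Why: Wittig methoxymethylenation; the ylide should add to the aldehyde much faster than to the hindered aryl pivalate, and the alkene geometry does not matter because both isomers hydrolyse to the same aldehyde.

**Step 4**
Reactants: 4 2-methoxy-3-(2-methoxyethenyl)phenyl pivalate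
Product: 6 2-(2-methoxy-3-pivaloyloxyphenyl)acetic acid, via arylacetaldehyde 5 (not isolated)
Conditions: 2 M HCl, THF, 40 °C; then NaH2PO4, 2-methyl-2-butene, NaClO2, t-BuOH/H2O, 0 °C to rt
Reagents that add atoms: water, O; sodium chlorite, [Na+].[O-]Cl=O
Why: Acid hydrolysis of the enol ether followed in the same flask by Pinnick oxidation, so the enolisable arylacetaldehyde is not handled; the pivalate tolerates both stages and the alkene scavenger protects the anisole ring from hypochlorite.

**Step 5**
Reactants: 6 2-(2-methoxy-3-pivaloyloxyphenyl)acetic acid; 7 1,2,3,4-tetramethoxybenzene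
Product: 9 2-(2-methoxy-3-pivaloyloxyphenyl)-1-(2,3,4,5-tetramethoxyphenyl)ethan-1-one, via mixed trifluoroacetic anhydride 8 (not isolated)
Conditions: (CF3CO)2O, 85% H3PO4 (cat.), CH2Cl2, 0 °C to rt
Reagents that add atoms: none
Why: Friedel–Crafts acylation through the mixed anhydride; the two free positions of 7 are equivalent, so only one ketone can form, and without a strong Lewis acid the methyl ether ortho to the new carbonyl and the pivalate should both be kept.

**Step 6**
Reactants: 9 2-(2-methoxy-3-pivaloyloxyphenyl)-1-(2,3,4,5-tetramethoxyphenyl)ethan-1-one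
Product: 11 (Z)-3-hydroxy-2-(2-methoxy-3-pivaloyloxyphenyl)-1-(2,3,4,5-tetramethoxyphenyl)prop-2-en-1-one, via enaminone 10 (not isolated)
Conditions: t-BuOCH(NMe2)2, toluene, 70 °C; concentrate; then 1 M HCl, THF, rt
Reagents that add atoms: tert-butoxybis(dimethylamino)methane, CN(C)C(OC(C)(C)C)N(C)C; water, O
Why: Aminomethylenation of the doubly activated benzylic methylene with Bredereck's reagent, then acid hydrolysis of the vinylogous amide to the hydroxymethylene ketone, which should rest as the hydrogen-bonded Z enol.

**Step 7**
Reactants: 11 (Z)-3-hydroxy-2-(2-methoxy-3-pivaloyloxyphenyl)-1-(2,3,4,5-tetramethoxyphenyl)prop-2-en-1-one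
Product: 12 5,6,7,8-tetramethoxy-3-(2-methoxy-3-pivaloyloxyphenyl)chromen-4-one
Conditions: undivided cell, graphite anode, Pt cathode, Bu4NPF6 (0.1 M), (CF3)2CHOH, constant current 5 mA cm−2, 2.2 F mol−1, rt
Reagents that add atoms: none
Why: Proposed new method: anodic one-electron oxidation in hexafluoroisopropanol should put a radical cation on the tetramethoxybenzoyl ring; the Z enol holds its oxygen on the same side as the aroyl group, the fluorinated alcohol opens the internal O–H···O=C hydrogen bond so the C(=O)–Cα bond can rotate, and the enol oxygen then adds to C6, the only hydrogen-bearing carbon of that ring, after which loss of a second electron and two protons restores aromaticity while hydrogen is evolved at the cathode. The closest known reaction type is the anodic dehydrogenative C–O cyclisation of an arene with a tethered oxygen nucleophile, as in the lactonisation of biaryl-2-carboxylic acids to benzocoumarins and the closure of anilides to benzoxazoles; an enol oxygen has not been shown in this role. The pyranone ring closes in a 6-endo-trig mode with respect to the attacked C1=C6 arene bond, and no stereocentre is formed. Three selectivities are needed: attack at C6–H and not at the methoxy-bearing C2 (the ipso adduct cannot rearomatise by proton loss and should revert in the non-nucleophilic medium); attack on ring A and not on C6' of ring B, which would give a 3-aroylbenzofuran (the pivalate keeps ring B the poorer donor, so the hole should stay on the tetramethoxy ring); and bonding through oxygen and not carbon (Cα is fully substituted, so only oxygen can close a ring). The charge is kept near the theoretical 2 F mol−1 to limit further oxidation of the product.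

**Step 8**
Reactants: 12 5,6,7,8-tetramethoxy-3-(2-methoxy-3-pivaloyloxyphenyl)chromen-4-one
Product: 13 5-hydroxy-6,7,8-trimethoxy-3-(2-methoxy-3-pivaloyloxyphenyl)chromen-4-one
Conditions: BCl3 (1.2 equiv), CH2Cl2, −78 to 0 °C; then aq. NaHCO3
Reagents that add atoms: none
Why: Chelation-controlled Lewis-acid ether cleavage: boron binds between the C4 carbonyl and the peri 5-methoxy oxygen, so chloride should remove only that methyl group; the step is run while the 3'-oxygen is still an ester so that no free phenol can direct boron to the 2'-methoxy group.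

**Step 9**
Reactants: 13 5-hydroxy-6,7,8-trimethoxy-3-(2-methoxy-3-pivaloyloxyphenyl)chromen-4-one
Product: 14 5,3'-dihydroxy-6,7,8,2'-tetramethoxyisoflavone
Conditions: K2CO3 (1.5 equiv), MeOH, 0 °C to rt; then aq. NH4Cl
Reagents that add atoms: none
Why: Base-mediated transesterification (methanolysis) of the aryl pivalate; carbonate in methanol at or below room temperature should leave the pyranone ring closed and the methyl ethers untouched.

**Compound list**
1 | 2,3-dihydroxybenzaldehyde | O=Cc1cccc(O)c1O | starting material
2 | 3-hydroxy-2-methoxybenzaldehyde | COc1c(O)cccc1C=O | intermediate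
3 | 3-formyl-2-methoxyphenyl pivalate | COc1c(OC(=O)C(C)(C)C)cccc1C=O | intermediate
4 | 2-methoxy-3-(2-methoxyethenyl)phenyl pivalate (E/Z mixture, geometry not defined) | COC=Cc1cccc(OC(=O)C(C)(C)C)c1OC | intermediate
5 | 2-(2-methoxy-3-pivaloyloxyphenyl)acetaldehyde (not isolated) | O=CCc1cccc(OC(=O)C(C)(C)C)c1OC | intermediate
6 | 2-(2-methoxy-3-pivaloyloxyphenyl)acetic acid | OC(=O)Cc1cccc(OC(=O)C(C)(C)C)c1OC | intermediate
7 | 1,2,3,4-tetramethoxybenzene | COc1ccc(OC)c(OC)c1OC | starting material
8 | 2-(2-methoxy-3-pivaloyloxyphenyl)acetic trifluoroacetic anhydride (not isolated) | O=C(Cc1cccc(OC(=O)C(C)(C)C)c1OC)OC(=O)C(F)(F)F | intermediate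
9 | 2-(2-methoxy-3-pivaloyloxyphenyl)-1-(2,3,4,5-tetramethoxyphenyl)ethan-1-one | COc1c(OC)c(OC)c(OC)cc1C(=O)Cc1cccc(OC(=O)C(C)(C)C)c1OC | intermediate
10 | 3-(dimethylamino)-2-(2-methoxy-3-pivaloyloxyphenyl)-1-(2,3,4,5-tetramethoxyphenyl)prop-2-en-1-one (not isolated; alkene geometry not defined, either isomer hydrolyses to 11) | COc1c(OC)c(OC)c(OC)cc1C(=O)C(=CN(C)C)c1cccc(OC(=O)C(C)(C)C)c1OC | intermediate
11 | (Z)-3-hydroxy-2-(2-methoxy-3-pivaloyloxyphenyl)-1-(2,3,4,5-tetramethoxyphenyl)prop-2-en-1-one | COc1c(OC)c(OC)c(OC)cc1C(=O)\C(=C/O)c1cccc(OC(=O)C(C)(C)C)c1OC | intermediate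
12 | 5,6,7,8-tetramethoxy-3-(2-methoxy-3-pivaloyloxyphenyl)chromen-4-one | COc1c(OC(=O)C(C)(C)C)cccc1-c1coc2c(OC)c(OC)c(OC)c(OC)c2c1=O | intermediate
13 | 5-hydroxy-6,7,8-trimethoxy-3-(2-methoxy-3-pivaloyloxyphenyl)chromen-4-one | COc1c(OC(=O)C(C)(C)C)cccc1-c1coc2c(OC)c(OC)c(OC)c(O)c2c1=O | intermediate
14 | 5,3'-dihydroxy-6,7,8,2'-tetramethoxyisoflavone | COc1c(O)cccc1-c1coc2c(OC)c(OC)c(OC)c(O)c2c1=O | target

**Step count**
Total: 9 steps. Longest linear sequence: 9 steps (1 to 14); compound 7 enters unchanged at step 5.

**Steps most likely to fail**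

1. Step 7 (proposed new method). What may go wrong: the hole may sit on ring B or on the enol instead of ring A, leading to benzofuran closure, ipso attack at the methoxy-bearing carbon with loss of methanol, or oligomer films that passivate the anode. The fallback uses known chemistry and puts the ring oxygen on ring A before the pyranone is closed. It sets out from 7 and uses acid 6. Rieche formylation of 7 (Cl2CHOMe, TiCl4, CH2Cl2, 0 °C) should give 2,3,4,5-tetramethoxybenzaldehyde F1. Baeyer–Villiger oxidation (mCPBA, CH2Cl2) should give 2,3,4,5-tetramethoxyphenyl formate F2, which is methanolysed (K2CO3, MeOH) to 2,3,4,5-tetramethoxyphenol F3. C-acylation of F3 with acid 6 at its only free position, ortho to the hydroxyl (BF3·OEt2, 80 °C), should give 1-(2-hydroxy-3,4,5,6-tetramethoxyphenyl)-2-(2-methoxy-3-pivaloyloxyphenyl)ethan-1-one F4. Heating F4 with N,N-dimethylformamide dimethyl acetal (toluene, 90 °C) should form the 2-hydroxyaryl enaminone F5, which closes by addition of the phenol and loss of dimethylamine. The fallback comes back to the route at 12.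

2. Step 1. What may go wrong: alkylation through the minor but more nucleophilic 3-phenoxide tautomer, or double methylation, would give an isomer mixture that is hard to separate. The fallback fixes the regiochemistry through the dianion and sets out from 1. NaH (2.2 equiv) in DMSO and then BnBr (1.0 equiv) should alkylate the more reactive 3-oxygen to give 3-(benzyloxy)-2-hydroxybenzaldehyde F6. Methylation of the remaining phenol (MeI, K2CO3, DMF) should give 3-(benzyloxy)-2-methoxybenzaldehyde F7. Hydrogenolysis (H2, 1 atm, Pd/C, EtOAc, stopped after one equivalent of hydrogen) removes the benzyl group and comes back to the route at 2.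

3. Step 6. What may go wrong: the pivalate may be lost to liberated dimethylamine or tert-butoxide during aminomethylenation, and the formyl group may be lost by retro-Claisen cleavage during hydrolysis. The fallback replaces the basic condensation by Lewis-acid formylation of a silyl enol ether (Mukaiyama type) and sets out from 9. TMSOTf and Et3N (CH2Cl2, 0 °C) should give the trimethylsilyl enol ether F8. Trimethyl orthoformate with BF3·OEt2 (CH2Cl2, −78 °C) should give 3,3-dimethoxy-2-(2-methoxy-3-pivaloyloxyphenyl)-1-(2,3,4,5-tetramethoxyphenyl)propan-1-one F9 (racemic). Aqueous HCl in THF unmasks the aldehyde and comes back to the route at 11.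

**Further compounds**
F1 | step 7 | 2,3,4,5-tetramethoxybenzaldehyde | COc1cc(C=O)c(OC)c(OC)c1OC
F2 | step 7 | 2,3,4,5-tetramethoxyphenyl formate | COc1cc(OC=O)c(OC)c(OC)c1OC
F3 | step 7 | 2,3,4,5-tetramethoxyphenol | COc1cc(O)c(OC)c(OC)c1OC
F4 | step 7 | 1-(2-hydroxy-3,4,5,6-tetramethoxyphenyl)-2-(2-methoxy-3-pivaloyloxyphenyl)ethan-1-one | COc1c(O)c(C(=O)Cc2cccc(OC(=O)C(C)(C)C)c2OC)c(OC)c(OC)c1OC
F5 | step 7 | 3-(dimethylamino)-1-(2-hydroxy-3,4,5,6-tetramethoxyphenyl)-2-(2-methoxy-3-pivaloyloxyphenyl)prop-2-en-1-one (geometry not defined) | COc1c(O)c(C(=O)C(=CN(C)C)c2cccc(OC(=O)C(C)(C)C)c2OC)c(OC)c(OC)c1OC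
F6 | step 1 | 3-(benzyloxy)-2-hydroxybenzaldehyde | O=Cc1cccc(OCc2ccccc2)c1O
F7 | step 1 | 3-(benzyloxy)-2-methoxybenzaldehyde | COc1c(OCc2ccccc2)cccc1C=O
F8 | step 6 | 2-(2-methoxy-3-pivaloyloxyphenyl)-1-(2,3,4,5-tetramethoxyphenyl)-1-(trimethylsilyloxy)ethene (geometry not defined) | COc1c(OC)c(OC)c(OC)cc1C(O[Si](C)(C)C)=Cc1cccc(OC(=O)C(C)(C)C)c1OC
F9 | step 6 | 3,3-dimethoxy-2-(2-methoxy-3-pivaloyloxyphenyl)-1-(2,3,4,5-tetramethoxyphenyl)propan-1-one (racemic) | COc1c(OC)c(OC)c(OC)cc1C(=O)C(C(OC)OC)c1cccc(OC(=O)C(C)(C)C)c1OC
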